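**Plan**
- **Enabling feature.** The central ring is a 4,6-dialkylresorcinol, the dehydro form of a 4,6-disubstituted cyclohexane-1,3-dione. One ring C–O carbon, the ring carbon next to it, the two CH2 groups and the aryl ketone C=O form a 1,5-dioxygenated chain. This is the retron of a Michael addition of a dione-derived dienol ether to an aryl vinyl ketone.
- **Retrosynthetic cuts.** (a) The four O–benzyl bonds and the aromaticity of the central ring, back to a 3-benzyloxycyclohex-2-enone. (b) The ring C–CH2 bond of the dihydrochalcone arm. (c) The CH2–aryl bond to the 2-methoxy-4-oxyphenyl ring. (d) The ring C–CH(aryl) bond.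
- **Why the ring is carried unsaturated only in part.** The 4-hydroxy-2-methoxyphenyl ring is an electronic twin of the resorcinol, so substitution on the finished arene could not tell the two apart. A dienol silane is the only strong carbon nucleophile in its molecule and reacts at one defined carbon.
- **Forward order.** Cyclohexane-1,3-dione → benzyl vinylogous ester → arm 1 at C6 (Ir allylation, then hydroboration/Suzuki) → enolisation toward C4 → arm 2 at C4 (the union) → dehydrogenation to the arene → hydrogenolysis. No ring is built; the only ring event is the late aromatisation.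
- **Stereochemistry.** The single stereocentre comes from the chiral Ir–phosphoramidite catalyst of the allylation. The ring stereocentres are transient and vanish on aromatisation. Both 4-oxyphenyl-C3 units derive from one allylic alcohol.

Key step: step 11

Assumption: the (R,R,R) phosphoramidite is written for the (S)-configured allylation product of step 6; should the sense of induction prove opposite, the equally available (S,S,S) ligand is used.

Step 1
Reactants: 1 cyclohexane-1,3-dione
Product: 2 3-(benzyloxy)cyclohex-2-en-1-one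
Conditions: BnOH, TsOH·H2O (cat.), toluene, reflux, azeotropic removal of water
Reagents that add atoms: benzyl alcohol, OCc1ccccc1
Why: Acid-catalysed enol etherification of a symmetrical 1,3-dione (vinylogous esterification) should give a single product because both carbonyl groups are equivalent.

Step 2
Reactants: 2 3-(benzyloxy)cyclohex-2-en-1-one
Product: 3 {[5-(benzyloxy)cyclohexa-1,5-dien-1-yl]oxy}trimethylsilane
Conditions: LDA, THF, −78 °C; TMSCl, −78 °C → rt; non-aqueous work-up
Reagents that add atoms: chlorotrimethylsilane, C[Si](C)(C)Cl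
Why: Kinetic α′-deprotonation of a vinylogous ester (Stork–Danheiser regiochemistry) followed by O-silylation should give the 2-silyloxydiene with its free terminus at C6.

Step 3
Reactants: 4 4-(benzyloxy)benzaldehyde; 5 vinylmagnesium bromide
Product: 6 rac-1-[4-(benzyloxy)phenyl]prop-2-en-1-ol
Conditions: THF, 0 °C; then H2O
Reagents that add atoms: none
Why: Grignard 1,2-addition to a non-enolisable aromatic aldehyde is reliable, and the racemic carbinol centre is of no consequence because it is lost in steps 4 and 10.

Step 4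
Reactants: 6 rac-1-[4-(benzyloxy)phenyl]prop-2-en-1-ol
Product: 7 (E)-3-[4-(benzyloxy)phenyl]prop-2-en-1-ol
Conditions: TsOH·H2O (5 mol %), THF–H2O, rt, dilute
Reagents that add atoms: water, O
Why: Acid-catalysed 1,3-transposition of an allylic alcohol should work because ionisation gives a 4-alkoxyphenyl-stabilised allyl cation that water captures, under thermodynamic control, at the terminal carbon to give the conjugated (E)-cinnamyl alcohol.

Step 5
Reactants: 7 (E)-3-[4-(benzyloxy)phenyl]prop-2-en-1-ol
Product: 8 (E)-3-[4-(benzyloxy)phenyl]prop-2-en-1-yl tert-butyl carbonate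
Conditions: Boc2O, DMAP (cat.), CH2Cl2, 0 °C → rt
Reagents that add atoms: di-tert-butyl dicarbonate, CC(C)(C)OC(=O)OC(=O)OC(C)(C)C
Why: DMAP-catalysed O-acylation of a primary alcohol gives the carbonate leaving group for allyl–iridium formation, and the tert-butyl group is chosen so that the alkoxide released in step 6 is too hindered to exchange with the benzyloxy group of the vinylogous ester.

Step 6
Reactants: 3 {[5-(benzyloxy)cyclohexa-1,5-dien-1-yl]oxy}trimethylsilane; 8 (E)-3-[4-(benzyloxy)phenyl]prop-2-en-1-yl tert-butyl carbonate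
Product: 9 3-(benzyloxy)-6-{(1S)-1-[4-(benzyloxy)phenyl]prop-2-en-1-yl}cyclohex-2-en-1-one (C6 epimers)
Conditions: [Ir(cod)Cl]2 (2 mol %), (R,R,R)-binaphthol-derived N,N-bis(1-phenylethyl)phosphoramidite (4 mol %, pre-activated with n-PrNH2), KF, 18-crown-6, THF, rt
Reagents that add atoms: none
Why: Iridium-catalysed asymmetric allylic alkylation of a fluoride-activated enol silane of a vinylogous ester is a known reaction type in which the cyclometallated Ir–phosphoramidite directs attack to the aryl-bearing allyl terminus and fixes the allyl face, which sets the (S) centre, while the neighbouring ring centre C6 forms as a mixture that is erased later.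

Step 7
Reactants: 10 4-bromo-3-methoxyphenol
Product: 11 4-(benzyloxy)-1-bromo-2-methoxybenzene
Conditions: BnBr, K2CO3, DMF, rt
Reagents that add atoms: benzyl bromide, BrCc1ccccc1
Why: Williamson ether synthesis on a phenol is routine and leaves the aryl bromide and the methyl ether untouched.

Step 8
Reactants: 9 3-(benzyloxy)-6-{(1S)-1-[4-(benzyloxy)phenyl]prop-2-en-1-yl}cyclohex-2-en-1-one; 11 4-(benzyloxy)-1-bromo-2-methoxybenzene
Product: 13 3-(benzyloxy)-6-{(1S)-3-[4-(benzyloxy)-2-methoxyphenyl]-1-[4-(benzyloxy)phenyl]propyl}cyclohex-2-en-1-one (C6 epimers), via B-alkyl-9-BBN adduct 12 (not isolated)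
Conditions: 9-BBN-H (1.1 equiv), THF, 0 °C → rt; then 11, PdCl2(dppf) (5 mol %), K3PO4, H2O, DMF–THF, 50 °C
Reagents that add atoms: 9-borabicyclo[3.3.1]nonane, [H]B1C2CCCC1CCC2 (its boron stays only in 12)
Why: Anti-Markovnikov hydroboration of the monosubstituted alkene followed by B-alkyl Suzuki–Miyaura coupling should be selective because the ester-like vinylogous carbonyl group and its donor-substituted trisubstituted C=C bond are inert to 9-BBN at room temperature, and the stereocentre takes no part in the reacting bonds.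

Step 9
Reactants: 13 3-(benzyloxy)-6-{(1S)-3-[4-(benzyloxy)-2-methoxyphenyl]-1-[4-(benzyloxy)phenyl]propyl}cyclohex-2-en-1-one
Product: 14 tert-butyl[(3-(benzyloxy)-6-{(1S)-3-[4-(benzyloxy)-2-methoxyphenyl]-1-[4-(benzyloxy)phenyl]propyl}cyclohexa-1,3-dien-1-yl)oxy]dimethylsilane
Conditions: TBSOTf (1.2 equiv), Et3N (2 equiv), CH2Cl2, 0 °C → rt; cold NaHCO3 wash, used crude under argon
Reagents that add atoms: tert-butyldimethylsilyl triflate, CC(C)(C)[Si](C)(C)OS(=O)(=O)C(F)(F)F
Why: Soft enolisation (silyl triflate/amine) passes through a 1-silyloxy-3-benzyloxyallyl cation in which C4–H2 and C6–H are electronically alike, so the amine should remove the unhindered C4 hydrogen rather than the tertiary one beside the bulky diarylpropyl group, and reversible reprotonation by the ammonium salt funnels material to the less strained diene.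

Step 10
Reactants: 6 rac-1-[4-(benzyloxy)phenyl]prop-2-en-1-ol
Product: 15 1-[4-(benzyloxy)phenyl]prop-2-en-1-one
Conditions: activated MnO2 (excess), CH2Cl2, rt; filtered and used at once
Reagents that add atoms: none
Why: Manganese dioxide oxidation of an alcohol that is both benzylic and allylic is mild and selective, and immediate use avoids polymerisation of the vinyl ketone.

Step 11
Reactants: 14 tert-butyl[(3-(benzyloxy)-6-{(1S)-3-[4-(benzyloxy)-2-methoxyphenyl]-1-[4-(benzyloxy)phenyl]propyl}cyclohexa-1,3-dien-1-yl)oxy]dimethylsilane; 15 1-[4-(benzyloxy)phenyl]prop-2-en-1-one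
Product: 17 3-(benzyloxy)-6-{(1S)-3-[4-(benzyloxy)-2-methoxyphenyl]-1-[4-(benzyloxy)phenyl]propyl}-4-{3-[4-(benzyloxy)phenyl]-3-oxopropyl}cyclohex-2-en-1-one (C4 and C6 epimers), via aryl ketone enol silane 16 (not isolated)
Conditions: Tf2NH (2 mol %), CH2Cl2, −78 °C, slow addition of 15; then TBAF, AcOH, THF, 0 °C
Reagents that add atoms: none
Why: Vinylogous Mukaiyama–Michael addition: the silylium carrier TBSNTf2 (from Tf2NH and a trace of 14) O-silylates enone 15, the free diene terminus C4 of 14, onto which both the C1 silyloxy group (through C1=C2–C3=C4) and the C3 benzyloxy group push electron density, attacks the CH2 terminus, and the resulting 1-silyloxy-3-benzyloxyallyl cation passes its silyl group to the next enone, leaving enol silane 16 with the vinylogous ester restored. The closest known reaction type is the terminal-carbon Michael (or stepwise [4+2]) reaction of 1,3-dioxygenated dienes with vinyl ketones. No ring of the target is closed, and any bicyclo[2.2.2]octene formed by collapse of the ion pair carries a bridgehead silyloxy group β to the aryl ketone and should revert to 17 by retro-aldol cleavage in the fluoride quench. The new ring stereocentre C4, like C6, is not controlled and need not be, since both are erased in step 12, while the (S) centre of the side chain bears no acidic hydrogen and is untouched. Site selectivity (C4 over C2 and C6) follows from the largest donor coefficient at the free terminus and from C6 being sp3, and chemoselectivity over the dialkoxybenzene ring, which would compete in any electrophilic substitution of the finished resorcinol, follows from the far higher nucleophilicity of the dienol silane. Slow addition of 15 keeps the less nucleophilic enol silane 16 from adding to a second enone.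

Step 12
Reactants: 17 3-(benzyloxy)-6-{(1S)-3-[4-(benzyloxy)-2-methoxyphenyl]-1-[4-(benzyloxy)phenyl]propyl}-4-{3-[4-(benzyloxy)phenyl]-3-oxopropyl}cyclohex-2-en-1-one
Product: 20 3-{2-(benzyloxy)-5-[(1R)-3-[4-(benzyloxy)-2-methoxyphenyl]-1-[4-(benzyloxy)phenyl]propyl]-4-hydroxyphenyl}-1-[4-(benzyloxy)phenyl]propan-1-one, via bis-silylated dienol ether 18 (not isolated), via silylated arene 19 (not isolated)
Conditions: (a) TBSOTf (2.5 equiv), Et3N (4 equiv), CH2Cl2, 0 °C, NaHCO3 wash; (b) DDQ (1.05 equiv), CH2Cl2, −20 °C; (c) TBAF, AcOH, THF, 0 °C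
Reagents that add atoms: tert-butyldimethylsilyl triflate, CC(C)(C)[Si](C)(C)OS(=O)(=O)C(F)(F)F (its silyl groups stay only in 18 and 19)
Why: Silyl dienol ether formation followed by DDQ dehydrogenation is a standard cyclohexenone-to-phenol aromatisation in which hydride leaves from C5 because the cation is stabilised by both oxygen substituents at C1 and C3, loss of the last ring hydrogen should outrun attack of DDQ on benzylic positions or on the side-chain enol silane (whose oxidation would only give a chalcone that step 13 saturates), buffered fluoride then frees phenol and ketone, and the stereocentre is untouched, its descriptor changing to (R) only because the CIP ranking changes.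

Step 13
Reactants: 20 3-{2-(benzyloxy)-5-[(1R)-3-[4-(benzyloxy)-2-methoxyphenyl]-1-[4-(benzyloxy)phenyl]propyl]-4-hydroxyphenyl}-1-[4-(benzyloxy)phenyl]propan-1-one
Product: 21 3-{2,4-dihydroxy-5-[(1R)-3-(4-hydroxy-2-methoxyphenyl)-1-(4-hydroxyphenyl)propyl]phenyl}-1-(4-hydroxyphenyl)propan-1-one
Conditions: H2 (1 atm), 10% Pd/C, EtOAc–MeOH, rt, stopped at complete debenzylation
Reagents that add atoms: none
Why: Catalytic hydrogenolysis should cleave the four aryl benzyl ethers while the 4-oxygenated aryl ketone of a dihydrochalcone, the methyl ether and the diarylmethine centre are inert under neutral conditions at 1 atm.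

**Compound list**
1 | cyclohexane-1,3-dione | O=C1CCCC(=O)C1 | starting material
2 | 3-(benzyloxy)cyclohex-2-en-1-one | O=C1C=C(OCc2ccccc2)CCC1 | intermediate
3 | {[5-(benzyloxy)cyclohexa-1,5-dien-1-yl]oxy}trimethylsilane | C[Si](C)(C)OC1=CCCC(OCc2ccccc2)=C1 | intermediate
4 | 4-(benzyloxy)benzaldehyde | O=Cc1ccc(OCc2ccccc2)cc1 | starting material
5 | vinylmagnesium bromide | C=C[Mg]Br | starting material
6 | rac-1-[4-(benzyloxy)phenyl]prop-2-en-1-ol | C=CC(O)c1ccc(OCc2ccccc2)cc1 | intermediate
7 | (E)-3-[4-(benzyloxy)phenyl]prop-2-en-1-ol | OC/C=C/c1ccc(OCc2ccccc2)cc1 | intermediate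
8 | (E)-3-[4-(benzyloxy)phenyl]prop-2-en-1-yl tert-butyl carbonate | CC(C)(C)OC(=O)OC/C=C/c1ccc(OCc2ccccc2)cc1 | intermediate
9 | 3-(benzyloxy)-6-{(1S)-1-[4-(benzyloxy)phenyl]prop-2-en-1-yl}cyclohex-2-en-1-one, C6 epimers | C=C[C@H](c1ccc(OCc2ccccc2)cc1)C1CCC(OCc2ccccc2)=CC1=O | intermediate
10 | 4-bromo-3-methoxyphenol | COc1cc(O)ccc1Br | starting material
11 | 4-(benzyloxy)-1-bromo-2-methoxybenzene | COc1cc(OCc2ccccc2)ccc1Br | intermediate
12 | B-alkyl-9-BBN adduct of 9, (S) side-chain centre | C1CC2CCCC(C1)B2CC[C@H](c1ccc(OCc2ccccc2)cc1)C1CCC(OCc2ccccc2)=CC1=O | intermediate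
13 | 3-(benzyloxy)-6-{(1S)-3-[4-(benzyloxy)-2-methoxyphenyl]-1-[4-(benzyloxy)phenyl]propyl}cyclohex-2-en-1-one, C6 epimers | COc1cc(OCc2ccccc2)ccc1CC[C@H](c1ccc(OCc2ccccc2)cc1)C1CCC(OCc2ccccc2)=CC1=O | intermediate
14 | 1-TBSO-3-benzyloxy-6-[(1S)-diarylpropyl]cyclohexa-1,3-diene (full name in step 9) | COc1cc(OCc2ccccc2)ccc1CC[C@H](c1ccc(OCc2ccccc2)cc1)C1CC=C(OCc2ccccc2)C=C1O[Si](C)(C)C(C)(C)C | intermediate
15 | 1-[4-(benzyloxy)phenyl]prop-2-en-1-one | C=CC(=O)c1ccc(OCc2ccccc2)cc1 | intermediate
16 | TBS enol ether (at the aryl ketone) of 17, (S) side-chain centre | COc1cc(OCc2ccccc2)ccc1CC[C@H](c1ccc(OCc2ccccc2)cc1)C1CC(CC=C(O[Si](C)(C)C(C)(C)C)c2ccc(OCc3ccccc3)cc2)C(OCc2ccccc2)=CC1=O | intermediate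
17 | 3-(benzyloxy)-6-[(1S)-diarylpropyl]-4-{3-[4-(benzyloxy)phenyl]-3-oxopropyl}cyclohex-2-en-1-one, C4 and C6 epimers (full name in step 11) | COc1cc(OCc2ccccc2)ccc1CC[C@H](c1ccc(OCc2ccccc2)cc1)C1CC(CCC(=O)c2ccc(OCc3ccccc3)cc2)C(OCc2ccccc2)=CC1=O | intermediate
18 | bis-TBS derivative of 17: ring 1-silyloxy-3-benzyloxy-1,3-diene and side-chain enol silane, (S) | COc1cc(OCc2ccccc2)ccc1CC[C@H](c1ccc(OCc2ccccc2)cc1)C1CC(CC=C(O[Si](C)(C)C(C)(C)C)c2ccc(OCc3ccccc3)cc2)=C(OCc2ccccc2)C=C1O[Si](C)(C)C(C)(C)C | intermediate
19 | aromatised bis-TBS compound: aryl TBS ether and side-chain enol silane, (R) | COc1cc(OCc2ccccc2)ccc1CC[C@H](c1ccc(OCc2ccccc2)cc1)c1cc(CC=C(O[Si](C)(C)C(C)(C)C)c2ccc(OCc3ccccc3)cc2)c(OCc2ccccc2)cc1O[Si](C)(C)C(C)(C)C | intermediate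
20 | 3-{2-(benzyloxy)-5-[(1R)-3-[4-(benzyloxy)-2-methoxyphenyl]-1-[4-(benzyloxy)phenyl]propyl]-4-hydroxyphenyl}-1-[4-(benzyloxy)phenyl]propan-1-one | COc1cc(OCc2ccccc2)ccc1CC[C@H](c1ccc(OCc2ccccc2)cc1)c1cc(CCC(=O)c2ccc(OCc3ccccc3)cc2)c(OCc2ccccc2)cc1O | intermediate
21 | 3-{2,4-dihydroxy-5-[(1R)-3-(4-hydroxy-2-methoxyphenyl)-1-(4-hydroxyphenyl)propyl]phenyl}-1-(4-hydroxyphenyl)propan-1-one | COc1cc(O)ccc1CC[C@H](c1ccc(O)cc1)c1cc(CCC(=O)c2ccc(O)cc2)c(O)cc1O | target

**Count**
Total steps: 13.
Longest linear sequence: 9 steps (4 → 6 → 7 → 8 → 9 → 13 → 14 → 17 → 20 → 21).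

**Steps most likely to fail**

1. **Step 11.** Acid-induced oligomerisation of the vinyl ketone, protodesilylation of the diene before C–C bond formation, or competing attack through C2 may erode the union. The fallback sets out from 14 and comes back at 17. It replaces the Lewis-acid conjugate addition by a catalyst-free cycloaddition and fragmentation.
   - Compounds 14 and 15 are heated in toluene (80 °C, BHT) to undergo a Diels–Alder reaction. The same free terminus C4 bonds to the CH2 carbon of the enone.
   - This should give {5-(benzyloxy)-1-[(tert-butyldimethylsilyl)oxy]-7-[(1S)-diarylpropyl]bicyclo[2.2.2]oct-5-en-2-yl}[4-(benzyloxy)phenyl]methanone F1.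
   - TBAF in THF, followed by an acetic acid quench, unmasks the bridgehead alkoxide. Retro-aldol cleavage of the bond to the acyl-bearing carbon is the only possible fragmentation while the enol ether is intact, and it opens the bicycle to 17.

2. **Step 9.** Proton loss from C6 instead of C4, or formation of a mixture of dienes, would leave no usable nucleophilic terminus. The fallback sets out from 13 and comes back at 20. It makes the regiochemistry of enolisation irrelevant by aromatising first and forming the same ring C–CH2 bond with palladium.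
   - The crude mixture of 14 and its C1=C6 regioisomeric dienol silane F2 is dehydrogenated with DDQ to the aryl silyl ether F3.
   - Buffered TBAF gives 5-(benzyloxy)-2-[(1R)-diarylpropyl]phenol F4.
   - The free hydroxyl group of F4 makes this ring the most reactive one, so NBS at low temperature should brominate para to it and give the 4-bromophenol F5.
   - A Heck reaction of F5 with allylic alcohol 6 follows (Pd(OAc)2, P(o-tol)3, NaHCO3, DMF, 90 °C). β-Hydride elimination toward the carbinol carbon and tautomerisation deliver the saturated ketone, which gives 20.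

3. **Step 12.** Hydride abstraction from the electron-rich benzylic or diarylmethine C–H bonds once the arene has formed would erode the stereocentre, and incomplete enolisation may also lower the outcome. The fallback sets out from 18 and comes back at 21. It replaces outer-sphere hydride abstraction by inner-sphere dehydrosilylation.
   - A double Saegusa–Ito oxidation of 18 is run with Pd(OAc)2 in MeCN–DMSO.
   - On the ring it proceeds through carbon-bound palladium enolates and β-hydride elimination from C5, giving a dienone that tautomerises to the phenol.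
   - On the side chain it eliminates from the benzylic CH2, so the product should be the (E)-chalcone phenol F6.
   - F6 is submitted to the conditions of step 13, which saturate the C=C bond and remove the benzyl groups to give 21.

**Further compounds**
F1 | step 11 | {5-(benzyloxy)-1-[(tert-butyldimethylsilyl)oxy]-7-{(1S)-3-[4-(benzyloxy)-2-methoxyphenyl]-1-[4-(benzyloxy)phenyl]propyl}bicyclo[2.2.2]oct-5-en-2-yl}[4-(benzyloxy)phenyl]methanone | COc1cc(OCc2ccccc2)ccc1CC[C@H](c1ccc(OCc2ccccc2)cc1)C1CC2CC(C(=O)c3ccc(OCc4ccccc4)cc3)C1(O[Si](C)(C)C(C)(C)C)C=C2OCc1ccccc1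
F2 | step 9 | tert-butyl[(5-(benzyloxy)-2-{(1R)-3-[4-(benzyloxy)-2-methoxyphenyl]-1-[4-(benzyloxy)phenyl]propyl}cyclohexa-1,5-dien-1-yl)oxy]dimethylsilane | COc1cc(OCc2ccccc2)ccc1CC[C@H](c1ccc(OCc2ccccc2)cc1)C1=C(O[Si](C)(C)C(C)(C)C)C=C(OCc2ccccc2)CC1
F3 | step 9 | tert-butyl(5-(benzyloxy)-2-{(1R)-3-[4-(benzyloxy)-2-methoxyphenyl]-1-[4-(benzyloxy)phenyl]propyl}phenoxy)dimethylsilane | COc1cc(OCc2ccccc2)ccc1CC[C@H](c1ccc(OCc2ccccc2)cc1)c1ccc(OCc2ccccc2)cc1O[Si](C)(C)C(C)(C)C
F4 | step 9 | 5-(benzyloxy)-2-{(1R)-3-[4-(benzyloxy)-2-methoxyphenyl]-1-[4-(benzyloxy)phenyl]propyl}phenol | COc1cc(OCc2ccccc2)ccc1CC[C@H](c1ccc(OCc2ccccc2)cc1)c1ccc(OCc2ccccc2)cc1O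
F5 | step 9 | 5-(benzyloxy)-4-bromo-2-{(1R)-3-[4-(benzyloxy)-2-methoxyphenyl]-1-[4-(benzyloxy)phenyl]propyl}phenol | COc1cc(OCc2ccccc2)ccc1CC[C@H](c1ccc(OCc2ccccc2)cc1)c1cc(Br)c(OCc2ccccc2)cc1O
F6 | step 12 | (E)-3-{2-(benzyloxy)-5-[(1R)-3-[4-(benzyloxy)-2-methoxyphenyl]-1-[4-(benzyloxy)phenyl]propyl]-4-hydroxyphenyl}-1-[4-(benzyloxy)phenyl]prop-2-en-1-one | COc1cc(OCc2ccccc2)ccc1CC[C@H](c1ccc(OCc2ccccc2)cc1)c1cc(/C=C/C(=O)c2ccc(OCc3ccccc3)cc2)c(OCc2ccccc2)cc1O
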